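You sent one question and a hunch, so here is the question first, with the flask and its steps.

J 0.010 M; time 6.0 h

    E + Z ⇌ E.Z, settled at all times (K1 = 42 M⁻¹)
    J + E → L + Z (k2 = 32.4 M⁻¹ min⁻¹)

1. the equivalents of E at which the part of the J that has reacted at 6.0 h is just 70%

We would reckon this flask from its last E. At the target, J stands at c(J) = 0.00300 M and Z, with E.Z counted, at c(Z) = 0.00700 M, which we take as free Z for the last E. The step to L takes free E, and the free share of E is then 1/(1 + K1·c(Z)). So the lifetime of the last E, meaning the time in which the remaining E, free and bound together, falls by a factor e with c(J) and c(Z) held at these values, is (1 + K1·c(Z))/(k2·c(J)) = 13.3 min.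

This lifetime marks the crossing, and we hold it against the run time. This run lasts 27.1 lifetimes, so E is the limiting reagent and we would charge c(E) = 0.00700 M, which is 70% of the J in equivalents.

Your forecast says 0.7 equiv, on the ground that “E is used up almost completely”.

The simulation gives 0.700 equiv for this flask, so the forecast stands. In this flask, the half-life of E by the step from J + E to L + Z at 0.0484 h is 0.055 h, much shorter than the run of 6.0 h, and our lifetime of the last E, 13.3 min, is shorter than 1.50 h. J used stands at 68.7% of the J charged after 0.600 h and at 70.0% after 1.50 h.

Its constants are invented, and the outcome is calculated.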